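**Retrosynthetic overview**

1. Feature: in ring C, O1 joins the stereogenic benzylic C2 to the aromatic C8a of ring A, and the C2–O and C4=O groups stand in a 1,3 (aldol) relationship.
2. Target 16 ⇐ tris-MOM flavanone 15 ⇐ flavan-4-ol 14 (phenols masked, C4 at the alcohol level so that no base-labile β-hydroxy ketone is exposed).
3. Key disconnection O1–C8a of 14 ⇒ bromo diol 13; zerovalent-palladium-catalysed intramolecular aryl etherification closes ring C without touching the C2–O bond, so the carbinol configuration is carried over.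
4. 13 ⇐ anti reduction of β-hydroxy ketone 12 ⇐ asymmetric boron aldol (C2–C3 bond and C2 stereocentre) of ring-A methyl ketone 6 with ring-B aldehyde 9.
5. 6 from 5-bromoresorcinol (acetylation, diiodination, MOM, double Stille prenylation); 9 from 4-hydroxy-3-iodobenzaldehyde (MOM, Stille). Rings A and B are bought as benzenes; ring C is the only ring formed (step 9).

Key step: step 9

Remark: flavanone numbering is used (ring A = C4a–C8a, ring B = 2-aryl, ring C = pyranone); because C4 ends as a ketone, its carbinol configuration in 13 and 14 serves only to give single, defined compounds.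

**Route**

Step 1
Reactants: 1 5-bromoresorcinol
Product: 2 1-(2-bromo-4,6-dihydroxyphenyl)ethan-1-one
Conditions: AcOH, BF3·OEt2 (Lewis acid promoter), 90 °C; aq. NaOAc work-up
Reagents that add atoms: acetic acid, CC(=O)O
Why: Friedel–Crafts (Nencki-type) C-acetylation of a resorcinol should occur at C4, para to one hydroxyl and ortho to the other, as with other 5-substituted resorcinols, the position between the two hydroxyls being the less reactive one towards acylation.

Step 2
Reactants: 2 1-(2-bromo-4,6-dihydroxyphenyl)ethan-1-one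
Product: 3 1-(2-bromo-4,6-dihydroxy-3,5-diiodophenyl)ethan-1-one
Conditions: NIS (2.1 equiv), DMF, 0 °C → rt
Reagents that add atoms: N-iodosuccinimide, O=C1CCC(=O)N1I
Why: Electrophilic aromatic iodination of the free resorcinol should fill the only two ring C–H positions left, both ortho/para to hydroxyl, so no regiochemical choice remains.

Step 3
Reactants: 3 1-(2-bromo-4,6-dihydroxy-3,5-diiodophenyl)ethan-1-one
Product: 4 1-[2-bromo-3,5-diiodo-4,6-bis(methoxymethoxy)phenyl]ethan-1-one
Conditions: MOMCl (3 equiv), i-Pr2NEt, DMF, 0 → 40 °C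
Reagents that add atoms: chloromethyl methyl ether, COCCl
Why: Williamson-type O-alkylation (MOM ether formation) of both phenols, which are acidic enough (iodine-flanked) to be ionised by the amine base without enolising the ketone.

Step 4
Reactants: 4 1-[2-bromo-3,5-diiodo-4,6-bis(methoxymethoxy)phenyl]ethan-1-one; 5 tributyl(3-methylbut-2-en-1-yl)stannane (2.5 equiv)
Product: 6 1-[2-bromo-4,6-bis(methoxymethoxy)-3,5-bis(3-methylbut-2-en-1-yl)phenyl]ethan-1-one
Conditions: Pd(PPh3)4 (10 mol%), CuI (20 mol%), DMF, 70 °C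
Reagents that add atoms: none
Why: Twofold Stille coupling, in which zerovalent palladium should insert into the two C–I bonds much faster than into the hindered, electron-rich C–Br bond, and the prenylstannane is expected to deliver the linear prenyl group.

Step 5
Reactants: 7 4-hydroxy-3-iodobenzaldehyde
Product: 8 3-iodo-4-(methoxymethoxy)benzaldehyde
Conditions: MOMCl, i-Pr2NEt, CH2Cl2, 0 °C → rt
Reagents that add atoms: chloromethyl methyl ether, COCCl
Why: Standard MOM ether formation (O-alkylation) of an acidic para-formyl phenol.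

Step 6
Reactants: 8 3-iodo-4-(methoxymethoxy)benzaldehyde; 5 tributyl(3-methylbut-2-en-1-yl)stannane
Product: 9 4-(methoxymethoxy)-3-(3-methylbut-2-en-1-yl)benzaldehyde
Conditions: Pd(PPh3)4 (5 mol%), DMF, 80 °C
Reagents that add atoms: none
Why: Stille coupling of an aryl iodide with the allylic stannane under neutral conditions that leave the aldehyde untouched and should give the linear prenyl arene.

Step 7
Reactants: 6 1-[2-bromo-4,6-bis(methoxymethoxy)-3,5-bis(3-methylbut-2-en-1-yl)phenyl]ethan-1-one; 9 4-(methoxymethoxy)-3-(3-methylbut-2-en-1-yl)benzaldehyde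
Product: 12 (3S)-1-[2-bromo-4,6-bis(methoxymethoxy)-3,5-bis(3-methylbut-2-en-1-yl)phenyl]-3-hydroxy-3-[4-(methoxymethoxy)-3-(3-methylbut-2-en-1-yl)phenyl]propan-1-one, via enol diisopinocampheylborinate 10 (not isolated), via boron aldolate 11 (not isolated)
Conditions: (+)-Ipc2BCl [from (−)-α-pinene], Et3N, Et2O, 0 °C; then 9, −78 → −20 °C; H2O2, MeOH, pH 7 buffer, 0 °C
Reagents that add atoms: none
Why: Paterson-type asymmetric boron aldol, in which the chloroborane and Et3N enolise the methyl ketone to enol borinate 10, which adds to the aldehyde through a cyclic six-membered transition state to give aldolate 11; methyl ketone enolates carrying (−)-Ipc ligands attack the re face of aldehydes, so the (+)-reagent should attack the si face, which for this aryl aldehyde gives the (S)-carbinol.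

Step 8
Reactants: 12 (3S)-β-hydroxy ketone
Product: 13 (1S,3S)-1-[2-bromo-4,6-bis(methoxymethoxy)-3,5-bis(3-methylbut-2-en-1-yl)phenyl]-3-[4-(methoxymethoxy)-3-(3-methylbut-2-en-1-yl)phenyl]propane-1,3-diol
Conditions: Me4NBH(OAc)3, MeCN/AcOH (1:1), −30 °C; aq. Rochelle salt/NaHCO3 work-up
Reagents that add atoms: none
Why: Evans–Saksena reduction, in which the C3 hydroxyl exchanges onto boron and delivers hydride intramolecularly through a chair transition state to give the 1,3-anti diol, hence (1S) at the new carbinol, the cold medium sparing the MOM ethers.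

Step 9
Reactants: 13 (1S,3S)-bromo diol
Product: 14 (2S,4S)-5,7-bis(methoxymethoxy)-2-[4-(methoxymethoxy)-3-(3-methylbut-2-en-1-yl)phenyl]-6,8-bis(3-methylbut-2-en-1-yl)-3,4-dihydro-2H-chromen-4-ol (2,4-cis flavan-4-ol)
Conditions: Pd(OAc)2 (5 mol%), t-BuXPhos (2-di-tert-butylphosphino-2′,4′,6′-triisopropylbiphenyl, 7.5 mol%), Cs2CO3 (1.5 equiv), toluene, 80 °C
Reagents that add atoms: none
Why: Pd(OAc)2 is reduced in situ to a zerovalent palladium–phosphine complex that inserts into the C8a–Br bond; the C2 hydroxyl then binds, is deprotonated by Cs2CO3, and C–O reductive elimination from the seven-membered oxapalladacycle forms O1–C8a. The closest known reaction type is the palladium-catalysed intramolecular etherification of secondary alcohols tethered to an ortho-bromoarene, giving chromans (Buchwald–Hartwig C–O coupling). Ring C is closed as a six-membered ring by this reductive elimination, formally a 6-exo attack of oxygen on the aryl carbon. No stereocentre is formed: C2 is retained because its C–O bond is never broken, and C4 is untouched. The step needs the C2 hydroxyl to react in preference to the C4 hydroxyl, which ring size secures (the C4 oxygen could only give a four-membered ring, and its five-membered chelate holds the C4–H poorly aligned for β-hydride elimination), and it needs reductive elimination to outrun β-hydride elimination, which the bulky di-tert-butylbiaryl phosphine secures. Heck-type insertion into the neighbouring C8 prenyl group would require a four-membered or 5-endo closure and should not compete.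

Step 10
Reactants: 14 (2S,4S)-flavan-4-ol
Product: 15 (2S)-5,7-bis(methoxymethoxy)-2-[4-(methoxymethoxy)-3-(3-methylbut-2-en-1-yl)phenyl]-6,8-bis(3-methylbut-2-en-1-yl)-2,3-dihydro-4H-chromen-4-one
Conditions: Dess–Martin periodinane, NaHCO3, CH2Cl2, 0 °C → rt
Reagents that add atoms: none
Why: Dess–Martin oxidation of the secondary benzylic alcohol under buffered, non-basic conditions, which avoids the base-induced ring opening to the chalcone that would scramble C2.

Step 11
Reactants: 15 (2S)-tris-MOM flavanone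
Product: 16 (2S)-5,7-dihydroxy-2-[4-hydroxy-3-(3-methylbut-2-en-1-yl)phenyl]-6,8-bis(3-methylbut-2-en-1-yl)-2,3-dihydro-4H-chromen-4-one (CID158519)
Conditions: HCl (ca. 1 M in MeOH), 0 °C → rt, stopped at full conversion
Reagents that add atoms: none
Why: Acid-catalysed transacetalisation of the three aryl MOM ethers to methanol, a standard deprotection of prenylated flavanones, run cold and briefly so that the prenyl groups do not cyclise onto the freed phenols and C2 is not epimerised.

**Compound list**

1 | 5-bromoresorcinol (5-bromobenzene-1,3-diol) | Oc1cc(O)cc(Br)c1 | starting material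
2 | 1-(2-bromo-4,6-dihydroxyphenyl)ethan-1-one | CC(=O)c1c(O)cc(O)cc1Br | intermediate
3 | 1-(2-bromo-4,6-dihydroxy-3,5-diiodophenyl)ethan-1-one | CC(=O)c1c(O)c(I)c(O)c(I)c1Br | intermediate
4 | 1-[2-bromo-3,5-diiodo-4,6-bis(methoxymethoxy)phenyl]ethan-1-one | CC(=O)c1c(OCOC)c(I)c(OCOC)c(I)c1Br | intermediate
5 | tributyl(3-methylbut-2-en-1-yl)stannane | CCCC[Sn](CCCC)(CCCC)CC=C(C)C | starting material
6 | 1-[2-bromo-4,6-bis(methoxymethoxy)-3,5-bis(3-methylbut-2-en-1-yl)phenyl]ethan-1-one | CC(=O)c1c(OCOC)c(CC=C(C)C)c(OCOC)c(CC=C(C)C)c1Br | intermediate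
7 | 4-hydroxy-3-iodobenzaldehyde | O=Cc1ccc(O)c(I)c1 | starting material
8 | 3-iodo-4-(methoxymethoxy)benzaldehyde | O=Cc1ccc(OCOC)c(I)c1 | intermediate
9 | 4-(methoxymethoxy)-3-(3-methylbut-2-en-1-yl)benzaldehyde | O=Cc1ccc(OCOC)c(CC=C(C)C)c1 | intermediate
10 | enol diisopinocampheylborinate of ketone 6 (not isolated) | C=C(OB([C@H]1C[C@H]2C[C@H](C2(C)C)[C@@H]1C)[C@H]1C[C@H]2C[C@H](C2(C)C)[C@@H]1C)c1c(OCOC)c(CC=C(C)C)c(OCOC)c(CC=C(C)C)c1Br | intermediate
11 | O-diisopinocampheylboryl aldolate of 12 (not isolated) | CC(C)=CCc1cc([C@@H](OB([C@H]2C[C@H]3C[C@H](C3(C)C)[C@@H]2C)[C@H]2C[C@H]3C[C@H](C3(C)C)[C@@H]2C)CC(=O)c2c(OCOC)c(CC=C(C)C)c(OCOC)c(CC=C(C)C)c2Br)ccc1OCOC | intermediate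
12 | (3S)-1-[2-bromo-4,6-bis(methoxymethoxy)-3,5-bis(3-methylbut-2-en-1-yl)phenyl]-3-hydroxy-3-[4-(methoxymethoxy)-3-(3-methylbut-2-en-1-yl)phenyl]propan-1-one | CC(C)=CCc1cc([C@@H](O)CC(=O)c2c(OCOC)c(CC=C(C)C)c(OCOC)c(CC=C(C)C)c2Br)ccc1OCOC | intermediate
13 | (1S,3S)-1-[2-bromo-4,6-bis(methoxymethoxy)-3,5-bis(3-methylbut-2-en-1-yl)phenyl]-3-[4-(methoxymethoxy)-3-(3-methylbut-2-en-1-yl)phenyl]propane-1,3-diol | CC(C)=CCc1cc([C@@H](O)C[C@H](O)c2c(OCOC)c(CC=C(C)C)c(OCOC)c(CC=C(C)C)c2Br)ccc1OCOC | intermediate
14 | (2S,4S)-5,7-bis(methoxymethoxy)-2-[4-(methoxymethoxy)-3-(3-methylbut-2-en-1-yl)phenyl]-6,8-bis(3-methylbut-2-en-1-yl)-3,4-dihydro-2H-chromen-4-ol | CC(C)=CCc1cc([C@@H]2C[C@H](O)c3c(OCOC)c(CC=C(C)C)c(OCOC)c(CC=C(C)C)c3O2)ccc1OCOC | intermediate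
15 | (2S)-5,7-bis(methoxymethoxy)-2-[4-(methoxymethoxy)-3-(3-methylbut-2-en-1-yl)phenyl]-6,8-bis(3-methylbut-2-en-1-yl)-2,3-dihydro-4H-chromen-4-one | CC(C)=CCc1cc([C@@H]2CC(=O)c3c(OCOC)c(CC=C(C)C)c(OCOC)c(CC=C(C)C)c3O2)ccc1OCOC | intermediate
16 | (2S)-5,7-dihydroxy-2-[4-hydroxy-3-(3-methylbut-2-en-1-yl)phenyl]-6,8-bis(3-methylbut-2-en-1-yl)-2,3-dihydro-4H-chromen-4-one (CID158519) | CC(C)=CCc1cc([C@@H]2CC(=O)c3c(O)c(CC=C(C)C)c(O)c(CC=C(C)C)c3O2)ccc1O | target

**Step count**

Total: 11 steps. Longest linear sequence: 9 steps (steps 1–4, then 7–11).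

**Steps most likely to fail**

Step 9 (key step). Oxidative addition at the di-ortho-substituted, electron-rich C8a–Br bond may be slow. β-Hydride elimination from the palladium alkoxide may also outrun C–O reductive elimination, which would give hydrodebromination and carbinol oxidation instead of ring closure. The fallback closes ring C at the other C–O bond (O1–C2) by a Mitsunobu displacement; this inverts C2 and therefore needs the (R)-carbinol. It sets out from ketone 6 and aldehyde 9 and comes back at flavanone 15. The aldol of step 7 would be run with (−)-Ipc2BCl to give the (3R)-β-hydroxy ketone F1. Me4NBH(OAc)3 reduction as in step 8 should give the (1R,3R)-bromo diol F2. Deprotonation of both hydroxyls with MeLi, bromine–lithium exchange with t-BuLi at −78 °C, trapping with B(OMe)3 and oxidation with H2O2/NaOH in one flask should give the (1R,3R)-phenol triol F3. PPh3/DIAD in THF at 0 °C should activate the less hindered ring-B carbinol, which the phenol displaces with inversion to give the (2S,4R)-flavan-4-ol F4 (2,4-trans). Dess–Martin oxidation as in step 10 then gives 15.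

Step 7. Enantiofacial discrimination may be incomplete, since methyl ketone aldols of this reagent class are usually only moderately to well selective and the electron-rich aldehyde needs the warmer end of the temperature range; carbonyl reduction by the chloroborane could also compete. The optical purity of 12 should therefore be checked before going on. The fallback sets the carbinol by reduction instead of by the aldol; it sets out from 6 and 9 and comes back at 12. An LDA-mediated aldol (THF, −78 °C) should give the racemic β-hydroxy ketone F5, and Dess–Martin oxidation the 1,3-diketone F6. Noyori asymmetric transfer hydrogenation with RuCl[(S,S)-TsDPEN](p-cymene) and HCO2H/Et3N should reduce only the unhindered ring-B carbonyl, with the (S) sense known for aryl ketones, and so return 12. Any further reduction at the hindered carbonyl should follow the same catalyst sense and lead directly to 13.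

Step 4. Oxidative addition and transmetalation at the two di-ortho-substituted C–I bonds may be sluggish, the preference for iodide over bromide may erode on forcing, and allyl transposition could give reverse-prenyl groups. The fallback installs both prenyl groups by aromatic Claisen rearrangement ortho to the 4-hydroxyl; it sets out from 2 and comes back at 6. Pd(PPh3)4-catalysed O-alkylation of the non-chelated 4-hydroxyl with tert-butyl 2-methylbut-3-en-2-yl carbonate (THF, 0 °C) should give the 1,1-dimethylallyl ether F7. Heating in PhNEt2 at about 130 °C should rearrange it to the ortho-prenyl phenol F8, drawn as the isomer prenylated between the two oxygens; the other ortho isomer converges in the next round. A second O-alkylation should give ether F9, and a second Claisen rearrangement into the last free ortho position the diprenyl ketone F10. MOMCl/i-Pr2NEt as in step 3 then gives 6.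

**Further compounds**

F1 | step 9 | (3R)-1-[2-bromo-4,6-bis(methoxymethoxy)-3,5-bis(3-methylbut-2-en-1-yl)phenyl]-3-hydroxy-3-[4-(methoxymethoxy)-3-(3-methylbut-2-en-1-yl)phenyl]propan-1-one | CC(C)=CCc1cc([C@H](O)CC(=O)c2c(OCOC)c(CC=C(C)C)c(OCOC)c(CC=C(C)C)c2Br)ccc1OCOC
F2 | step 9 | (1R,3R)-1-[2-bromo-4,6-bis(methoxymethoxy)-3,5-bis(3-methylbut-2-en-1-yl)phenyl]-3-[4-(methoxymethoxy)-3-(3-methylbut-2-en-1-yl)phenyl]propane-1,3-diol | CC(C)=CCc1cc([C@H](O)C[C@@H](O)c2c(OCOC)c(CC=C(C)C)c(OCOC)c(CC=C(C)C)c2Br)ccc1OCOC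
F3 | step 9 | (1R,3R)-1-[2-hydroxy-4,6-bis(methoxymethoxy)-3,5-bis(3-methylbut-2-en-1-yl)phenyl]-3-[4-(methoxymethoxy)-3-(3-methylbut-2-en-1-yl)phenyl]propane-1,3-diol | CC(C)=CCc1cc([C@H](O)C[C@@H](O)c2c(OCOC)c(CC=C(C)C)c(OCOC)c(CC=C(C)C)c2O)ccc1OCOC
F4 | step 9 | (2S,4R)-5,7-bis(methoxymethoxy)-2-[4-(methoxymethoxy)-3-(3-methylbut-2-en-1-yl)phenyl]-6,8-bis(3-methylbut-2-en-1-yl)-3,4-dihydro-2H-chromen-4-ol | CC(C)=CCc1cc([C@@H]2C[C@@H](O)c3c(OCOC)c(CC=C(C)C)c(OCOC)c(CC=C(C)C)c3O2)ccc1OCOC
F5 | step 7 | racemic 1-[2-bromo-4,6-bis(methoxymethoxy)-3,5-bis(3-methylbut-2-en-1-yl)phenyl]-3-hydroxy-3-[4-(methoxymethoxy)-3-(3-methylbut-2-en-1-yl)phenyl]propan-1-one | CC(C)=CCc1cc(C(O)CC(=O)c2c(OCOC)c(CC=C(C)C)c(OCOC)c(CC=C(C)C)c2Br)ccc1OCOC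
F6 | step 7 | 1-[2-bromo-4,6-bis(methoxymethoxy)-3,5-bis(3-methylbut-2-en-1-yl)phenyl]-3-[4-(methoxymethoxy)-3-(3-methylbut-2-en-1-yl)phenyl]propane-1,3-dione | CC(C)=CCc1cc(C(=O)CC(=O)c2c(OCOC)c(CC=C(C)C)c(OCOC)c(CC=C(C)C)c2Br)ccc1OCOC
F7 | step 4 | 1-[2-bromo-6-hydroxy-4-(2-methylbut-3-en-2-yloxy)phenyl]ethan-1-one | CC(=O)c1c(O)cc(OC(C)(C)C=C)cc1Br
F8 | step 4 | 1-[6-bromo-2,4-dihydroxy-3-(3-methylbut-2-en-1-yl)phenyl]ethan-1-one | CC(=O)c1c(O)c(CC=C(C)C)c(O)cc1Br
F9 | step 4 | 1-[6-bromo-2-hydroxy-4-(2-methylbut-3-en-2-yloxy)-3-(3-methylbut-2-en-1-yl)phenyl]ethan-1-one | CC(=O)c1c(O)c(CC=C(C)C)c(OC(C)(C)C=C)cc1Br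
F10 | step 4 | 1-[2-bromo-4,6-dihydroxy-3,5-bis(3-methylbut-2-en-1-yl)phenyl]ethan-1-one | CC(=O)c1c(O)c(CC=C(C)C)c(O)c(CC=C(C)C)c1Br
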